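**The ceiling.** In the proposed steps E, the product, forms from substrate Z and reagent Q one for one, while Q can also pass reversibly into G, so you write the balance of Q: charged Q = Q left + G + E. In both new flasks Q is the limiting reagent, 0.180 M against 0.30 M of Z, so E in percent of the Z charged cannot pass the Q ceiling, charged Q over charged Z, 60.0%.

| flask | Z | Q | temperature | remark | time |
|---|---|---|---|---|---|
| maple | 0.15 M | 0.18 M (fed, over 5.0 d) | 75 °C | run made earlier |  |
| alder | 0.22 M | 0.18 M (fed, over 5.0 d) | 95 °C | run made earlier |  |
| spring | 0.30 M | 0.180 M (fed, over 5.0 d) | 110 °C |  | 10 d |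
| midnight | 0.30 M | 0.180 M | 80 °C | everything together at the start | 10 d |

| run | time / d | E / % | Z / % |
|---|---|---|---|
| maple | 8.00 | 3.5 | 96.4 |
| maple | 15.0 | 7.3 | 92.8 |
| maple | 25.0 | 9.9 | 88.4 |
| maple | 30.0 | 12.1 | 86.7 |
| alder | 2.50 | 4.7 | 96.9 |
| alder | 5.00 | 10.7 | 89.0 |
| alder | 8.00 | 19.1 | 79.7 |
| alder | 10.0 | 23.4 | 76.6 |
| alder | 12.0 | 27.3 | 71.8 |

(standard deviation of a reading: 1 percentage point)

- which one finishes higher in amount of E, in percent of the Z charged ("neither" within 2 percentage points) (spring / midnight / neither)
- amount of E at the end, in percent of the Z charged, spring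
- amount of E at the end, in percent of the Z charged, midnight

**The floor.** At 8.00 d, alder at 95 °C shows 19.1% against 3.5% for maple at 75 °C. That ratio of 5.46 is a reading, loose with the scatter on the small figure, and alder differs from maple in Z as well. Carried evenly on to 110 °C, it gives a factor of 3.57. Alder held 0.0235 M of E at 5.00 d. Multiplying by that factor, and taking no credit for the richer Z of spring or for its days after the feed, I estimate spring above 28.0% of its Z.

**Midnight's bracket.** Midnight is hotter than maple, richer in Z and has its Q from the start, so I take the 0.00525 M of E in maple at 8.00 d as its estimated lower mark, 1.75%. Midnight is colder than alder, though richer in Z, so I place it, as an estimate and no strict limit, under the 23.4% of alder at 10.0 d. Spring's floor stands above that top, so my choice is spring.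

**The forecast.** It says spring, with 44% for spring and 9% for midnight, on the ground "The runs fit second-order Z + Q kinetics." Both numbers lie inside my brackets.

**The result.** Spring finishes at 48.3% and midnight at 5.74%.

    Z + Q → E, rate k1*[Z]^0.5*[Q]^0.5 (k = 1.40 × 10⁻⁴ min⁻¹, Ea = 121 kJ mol⁻¹)
    Q ⇌ G (K = 1.60, k = 2.40 × 10⁻⁴ min⁻¹, Ea = 119 kJ mol⁻¹, ΔH = −90.0 kJ mol⁻¹)
    (constants at 110 °C)

**Ceiling reused.** Spring stands 12 percentage points under its ceiling at 10 d, which is 0.0351 M of Q still uncounted in E: G holds 0.0292 M, and Q keeps 3.20% of its charge. Now take the neighbour, spring with 0.072 M of Q. Its ceiling is 24.0%, and at 10 d it gives 22.3% of E, with Q down to 0.17% of its charge and G at 0.00502 M.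

All runs are simulated for substances that don't exist; noise was put on by code.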